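The data were computed for an exercise; noise was put on by code.

- We leave flasks set for 80 min, longer than the 25.0 min in which the amber run at 25 °C fell to 23% of its substrate, so the first thing to know is how far substrate will have got when you come.

| flask | substrate | temperature | remark | time |
|---|---|---|---|---|
| amber | 0.75 M | 25 °C | run made earlier |  |
| cedar | 0.50 M | 25 °C |  | 80 min |
| larch | 0.50 M | 0 °C |  | 80 min |
| elm | 0.50 M |  | at 25 °C until 15 min, from then on at 0 °C | 80 min |

- amber (time / min: target / %, substrate / %): 3.00: 11, 79; 8.00: 18, 64; 15.0: 22, 40; 25.0: 33, 23

(scatter of a reading: 2 percentage points)

- the numbers in the tables scatter with a standard deviation of 2 percentage points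
- in a conversion other conformer counts as not yet reacted
- a reading or a percentage of target counts all its forms, free or not
- the earlier runs do not show what temperature does; that part of a forecast is a guess

1. the flask that comes out highest in amount of target, in percent of the substrate charged, or "all alike" when all lie within 1.5 percentage points (cedar / larch / elm / all alike)
2. target at the end, in percent of the substrate charged, cedar
3. target at the end, in percent of the substrate charged, larch
4. target at the end, in percent of the substrate charged, elm

- For cedar, at 25 °C, we take substrate to fall first-order, as the amber readings suggest, since in that order the percentage left does not depend on the charge, so the last amber reading, with its scatter, gives k = 0.0588 min⁻¹ and a half-life of 11.8 min, our estimate of the time in which c(substrate) halves at that temperature.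
- When you come at 80 min, cedar will have stood 6.78 half-lives, so we reckon c(substrate) at 0.907% of the charge.
- Leave cedar at its temperature until then; the last amber reading leaves about 44.0% of the charge as neither substrate nor target, more than the 33% of target, and the amber table reads these two species and no other, so for target we commit to no number of our own.
- The forecast does commit: 44% in cedar, “assuming target is stable”, 19% in larch and 32% in elm, with cedar highest.
- The flasks give 58.8% of target in cedar, 4.16% in larch and 23.3% in elm, so cedar stands highest.

    crystals ⇌ target, rate k1*(cs1 - [target]) while solid is left; crystals form when [target] > cs1 (solubility = 44.0 mM, k = 1.90 min⁻¹)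
    substrate → target (k = 0.0240 min⁻¹, Ea = 100 kJ mol⁻¹)
    substrate ⇌ other conformer (K = 2.20, k = 0.0440 min⁻¹, Ea = 81.0 kJ mol⁻¹, ΔH = −34.0 kJ mol⁻¹)
    target ⇌ isomer of the product (K = 1.50, k = 0.0190 min⁻¹, Ea = 86.0 kJ mol⁻¹, ΔH = −40.0 kJ mol⁻¹)
    other conformer → isomer of the product (k = 0.0740 min⁻¹, Ea = 86.0 kJ mol⁻¹)
    (constants at 25 °C)

With 11.8 min per half-life, we counted 6.78 in cedar for 0.907% of substrate left, and cedar holds 1.44%; elm, still at 25 °C up to its change of temperature at 15.0 min, counts 1.27 for 41.4%, and elm holds 39.3%. Yet cedar has not come to rest at 80 min: left until 800 min, its target rises from 58.8% to 86.8%, while isomer of the product falls from 38.4% to 13.2% and crystals, counted in target, grow from 49.8% to 78.0%.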